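**Two questions.** Two questions stand on this flask, and I answer both with one exponent.

| setting | ash | oak | maple | flask |
|---|---|---|---|---|
| substrate | 10 mM | 10 mM | 10 mM | 10 mM |
| reagent | 6 mM | 6 mM | 9 mM | 6.00 mM |
| free catalyst | 20 µM | 78 µM | 39 µM | 39 µM |
| remark | run made earlier | run made earlier | run made earlier |  |

- ash (time / min: target / %, substrate / %): 0.833: 1.3, 98.6; 2.00: 3.3, 97.3; 4.00: 6.9, 93.8; 6.00: 9.8, 89.3; 8.00: 12.1, 87.7; 12.0: 19.5, 80.9; 15.0: 22.0, 78.5
- oak (time / min: target / %, substrate / %): 2.00: 8.4, 90.8; 4.00: 18.0, 80.6; 6.00: 27.3, 73.0; 8.00: 33.0, 64.4; 10.0: 39.4, 57.8; 12.0: 45.7, 52.3; 15.0: 52.2, 46.8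
- maple (time / min: target / %, substrate / %): 3.00: 11.7, 88.9; 6.00: 17.9, 83.0; 8.00: 23.2, 76.2; 12.0: 35.0, 65.9; 15.0: 40.9, 58.4

(readings scatter by 1 percentage point)

1. factor on the rate of making target when 50% of the substrate are converted if free catalyst is charged twice over
2. factor on the rate when 50% of the substrate are converted if free catalyst is charged at 400 µM instead



**Main step.** I start from the main step by itself: catalyst turns substrate into target, and the rate follows the catalyst charged. The exponent on catalyst is then one, so the doubled charge gives a factor 2, and going from 39 µM to 400 µM gives 10.3.

**Fraction left.** Next I add what the readings show. For a first-order decay, ln(1/fraction left)/t is a rate constant. At 15.0 min the ash run has 78.5% of its substrate left, which reads as 0.0161 /min. The oak run has 46.8% left at 15.0 min, which reads as 0.0506 /min. From these I read n = 0.840, the order in catalyst: the logarithm of the rate ratio over the logarithm of the charge ratio. This n lies below one, so the factors drop to 1.79 and 7.07.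

**The reagent.** The maple run reads 0.0359 /min, faster than the 0.0283 /min that n gives at 6 mM reagent, so reagent counts. Assuming one reagent per substrate, reagent is the limiting reagent, and 16.7% of it is left at 50% conversion. I guess that whatever holds n down fills through reagent, so n climbs toward one there, and I commit to factors between my two pairs.

**The forecast.** The forecast gives 1.65 and 4: “I expect about 4×, with wide uncertainty”. Both stand lower than my lower pair.

**The result.** The flask gives 1.94 and 8.37, each between my pairs.

    reagent + free catalyst → catalyst intermediate A (k = 4400 /M/min)
    substrate + catalyst intermediate A → catalyst intermediate B (k = 2700 /M/min)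
    catalyst intermediate B → free catalyst + target (k = 32.0 /min)
    2 catalyst intermediate B ⇌ resting dimer, settled at all times (K = 57000 /M)

In this flask the resting dimer holds 22.0% of the catalyst charged at 1.20 min and 12.9% at 12.0 min. Turned back into an order at 50% conversion in this flask, the doubling gives 0.956, higher than the 0.840 read from ash and oak. On the flask at 400 µM, the reading 0.840 gives 7.07, while the factor 8.37 corresponds to an order of 0.913.

The earlier runs and the new flask were generated by integration from invented constants; noise was put on by code.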